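**Plan**

1. Locants are those of the target drawn as a hexahydronaphthalene and are kept for the same atoms in every intermediate: ring B = C1(=O), C2(CO2Me), C3(C16H33), C4, C4a, C8a; ring A = C4a, C5(CO2Me), C6(C16H33)=C7, C8(CO2Me), C8a.
2. Retrosynthesis: C2=C3 (Knoevenagel) and C1–C2 (Claisen) take ring B back to a δ-lactone (C1 carbonyl, ring O on C3); C6=C7 (ring-closing metathesis) opens ring A to a vinyl group on C8 and a 1-hexadecylvinyl group on C5.
3. C7 and the C5 carboxyl carbon of this seco compound are then joined as a silyl enol ether C=C, giving a temporary cyclohexene that a Diels–Alder disconnection (C8–C8a, C4a–C5) splits into an unsaturated lactone and a 2-silyloxy diene.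
4. Enabling feature: the only alkene of ring A, C6=C7, is unconjugated and flanked by the two ester-bearing methines C5 and C8, so C7–C8–C8a–C4a–C5–CO2 is a six-atom cyclohexene retron and both metathesis partners are isolated terminal alkenes.
5. Forward: lactone (steps 1–3) and diene (steps 4–7) → Diels–Alder (temporary ring) → ozonolysis and methylenation → metathesis closes ring A → Claisen, oxidation and Knoevenagel close ring B → esterification.
6. Stereochemistry: the C3 carbinol centre comes from a catalytic asymmetric allylation and steers an endo Diels–Alder reaction that sets C4a, C5, C8 and C8a in one event; the ring switch turns the old ring carbon into the exocyclic C5 ester (trans) while C8 stays cis; the C3 centre is finally oxidised away.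

Key step: step 11

Remark: (S)-BINAP is assumed to be the ligand enantiomer that gives the (R)-carbinol in step 1; if the sense is opposite, (R)-BINAP is used and nothing else changes. Pentadecylmagnesium bromide 7 is taken as the commercial THF solution.

**Step 1**
Reactants: 1 heptadecan-1-ol; 2 allyl acetate
Product: 3 (4R)-icos-1-en-4-ol
Conditions: [Ir(cod)Cl]2 (2.5 mol %), (S)-BINAP (5 mol %), 4-chloro-3-nitrobenzoic acid (10 mol %), Cs2CO3 (20 mol %), THF, 100 °C, sealed tube
Reagents that add atoms: none
Why: Iridium-catalysed transfer-hydrogenative carbonyl allylation from the alcohol oxidation level: the alcohol is dehydrogenated to heptadecanal in situ and the chiral cyclometalated iridium π-allyl complex transfers the allyl group to one aldehyde face, which sets the carbinol centre (future C3).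

**Step 2**
Reactants: 3 (4R)-icos-1-en-4-ol; 4 acryloyl chloride
Product: 5 (4R)-icos-1-en-4-yl prop-2-enoate
Conditions: Et3N, DMAP (cat.), CH2Cl2, 0 °C
Reagents that add atoms: none
Why: O-acylation of the secondary alcohol by the acid chloride; the stereocentre is not involved.

**Step 3**
Reactants: 5 (4R)-icos-1-en-4-yl prop-2-enoate
Product: 6 (6R)-6-hexadecyl-5,6-dihydro-2H-pyran-2-one
Conditions: second-generation Grubbs catalyst (H2IMes)(PCy3)Cl2Ru=CHPh (3 mol %), CH2Cl2 (5 mM), 40 °C
Reagents that add atoms: none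
Why: Ring-closing metathesis of a homoallyl acrylate to the α,β-unsaturated δ-lactone with loss of ethene, a routine closure that leaves the stereocentre untouched.

**Step 4**
Reactants: 7 pentadecylmagnesium bromide; 8 3-chloro-2-(chloromethyl)prop-1-ene
Product: 9 2-(chloromethyl)octadec-1-ene
Conditions: Li2CuCl4 (3 mol %), THF, −20 °C → rt, 8 in threefold excess
Reagents that add atoms: none
Why: Copper-catalysed allylic substitution of one chloride by the Grignard reagent; direct and allylic-transposed attack give the same product by symmetry, and the excess of 8 suppresses double substitution.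

**Step 5**
Reactants: 10 [(tert-butyldimethylsilyl)oxy]acetaldehyde; 11 N-methoxy-N-methyl-2-(triphenyl-λ5-phosphanylidene)acetamide
Product: 12 (2E)-4-[(tert-butyldimethylsilyl)oxy]-N-methoxy-N-methylbut-2-enamide
Conditions: CH2Cl2, rt
Reagents that add atoms: none
Why: Wittig olefination with a stabilised ylide, which should give the (E)-enamide.

**Step 6**
Reactants: 9 2-(chloromethyl)octadec-1-ene; 12 (2E)-4-[(tert-butyldimethylsilyl)oxy]-N-methoxy-N-methylbut-2-enamide
Product: 14 (2E)-1-[(tert-butyldimethylsilyl)oxy]-6-methylidenedocos-2-en-4-one, via allylmagnesium chloride 13 (not isolated)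
Conditions: Mg, THF, 0 °C; then 12, −78 → −20 °C; aq. NH4Cl
Reagents that add atoms: none
Why: Grignard formation and 1,2-addition to the Weinreb amide; the chelated tetrahedral intermediate prevents over-addition and releases the β,γ-unsaturated ketone only on mild quench, before it can isomerise into conjugation.

**Step 7**
Reactants: 14 (2E)-1-[(tert-butyldimethylsilyl)oxy]-6-methylidenedocos-2-en-4-one
Product: 15 (2E,4Z)-1,4-bis[(tert-butyldimethylsilyl)oxy]-6-methylidenedocosa-2,4-diene
Conditions: TBSOTf, Et3N, CH2Cl2, −78 → 0 °C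
Reagents that add atoms: tert-butyldimethylsilyl trifluoromethanesulfonate, CC(C)(C)[Si](C)(C)OS(=O)(=O)C(F)(F)F
Why: Soft enolisation at the doubly activated C5 methylene (the only α-CH of the ketone) gives the silyl dienol ether; the (4Z) geometry with the alkenyl group cis to the silyloxy group should be favoured by allylic strain and places both diene termini substituents outside.

**Step 8**
Reactants: 6 (6R)-6-hexadecyl-5,6-dihydro-2H-pyran-2-one; 15 (2E,4Z)-1,4-bis[(tert-butyldimethylsilyl)oxy]-6-methylidenedocosa-2,4-diene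
Product: 16 (3R)-6-[(tert-butyldimethylsilyl)oxy]-8-{[(tert-butyldimethylsilyl)oxy]methyl}-3-hexadecyl-5-(octadec-1-en-2-yl)-3,4,4a,5,8,8a-hexahydro-1H-isochromen-1-one (cis-fused; H-4a, H-5, H-8 and H-8a all cis; 3-hexadecyl cis to H-4a)
Conditions: PhMe (1 M), BHT (cat.), 150 °C, sealed tube
Reagents that add atoms: none
Why: Thermal normal-demand Diels–Alder reaction: the silyloxy group makes the alkenyl-bearing diene terminus nucleophilic so that it bonds to the lactone β-carbon (C4a) and the other terminus to the α-carbon (C8a), and the diene adds endo to the lactone carbonyl on the face anti to the pseudo-equatorial C3 hexadecyl group, which sets C4a, C5, C8 and C8a all-cis in one event under control of C3.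

**Step 9**
Reactants: 16 Diels–Alder adduct
Product: 17 2-[(6R)-3-{1-[(tert-butyldimethylsilyl)oxy]-3-oxopropan-2-yl}-6-hexadecyl-2-oxooxan-4-yl]-3-methylidenenonadecanoic acid (3,4-cis and 4,6-trans on the oxanone; side-chain centres as in 16)
Conditions: O3 (1.0 equiv, titrated CH2Cl2 solution), CH2Cl2, −78 °C; Me2S, −78 °C → rt; aq. pH 4 work-up
Reagents that add atoms: ozone, [O-][O+]=O
Why: Ozonolysis: the electron-rich trisubstituted silyl enol ether should react with ozone much faster than the 1,1-dialkyl alkene, so one equivalent cleaves only the temporary ring, C7 becoming the aldehyde and the enol ether carbon the C5 carboxylic acid after loss of the silyl group on work-up; no stereocentre is touched.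

**Step 10**
Reactants: 17 aldehyde acid
Product: 18 2-[(6R)-3-{1-[(tert-butyldimethylsilyl)oxy]but-3-en-2-yl}-6-hexadecyl-2-oxooxan-4-yl]-3-methylidenenonadecanoic acid (configuration as in 17)
Conditions: Ph3PCH3Br, KN(SiMe3)2, THF, −78 → 0 °C (3 equiv of ylide); aq. NaH2PO4
Reagents that add atoms: methyltriphenylphosphonium bromide, C[P+](c1ccccc1)(c1ccccc1)c1ccccc1.[Br-]
Why: Wittig methylenation with a non-stabilised ylide; the first equivalent turns the acid into its carboxylate, which shields C5–H, and the aldehyde should be olefinated at low temperature faster than it is enolised at C8.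

**Step 11**
Reactants: 18 diene acid
Product: 19 (3R)-8-{[(tert-butyldimethylsilyl)oxy]methyl}-3,6-dihexadecyl-1-oxo-3,4,4a,5,8,8a-hexahydro-1H-isochromene-5-carboxylic acid (cis-fused; H-8 cis and H-5 trans to H-4a and H-8a)
Conditions: second-generation Hoveyda–Grubbs catalyst (H2IMes)Cl2Ru=CH(C6H4-2-OiPr) (5 mol %), 1,4-benzoquinone (10 mol %), PhMe (5 mM), 80 °C
Reagents that add atoms: none
Why: Ring-closing olefin metathesis through ruthenacyclobutanes: the alkylidene loads on the vinyl group at C8, adds across the 1,1-disubstituted alkene on C5 and cycloreverts with loss of ethene. The closest known reaction type is the metathesis closure of 1,7-dienes to trisubstituted cyclohexenes. Ring A (C4a–C5–C6–C7–C8–C8a) is closed as a six-membered carbocycle by joining C6 and C7 as a double bond, cis-fused to the lactone. No stereocentre is created, and the four centres set in step 8 are carried over. Because the ring carbon of the temporary cyclohexene is now the exocyclic C5 carboxyl group and the former exocyclic alkenyl carbon is ring atom C6, the all-cis adduct becomes the C5-trans, C8-cis array of the target. The step needs ring closure in preference to oligomerisation and no migration of either alkene into conjugation; the two alkenes are the only ones present and sit on cis arms of adjacent lactone carbons, the free C5 acid leaves no base-labile ester α-hydrogen, and benzoquinone suppresses ruthenium hydride isomerisation.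

**Step 12**
Reactants: 19 bicyclic lactone acid
Product: 20 2-hexadecyl-6-[(2R)-2-hydroxyoctadecyl]-5-(3-methoxy-3-oxopropanoyl)-4-{[(tert-butyldimethylsilyl)oxy]methyl}cyclohex-2-ene-1-carboxylic acid (4,5-cis, 5,6-cis, 1,6-trans; may exist in part as the cyclic hemiketal)
Conditions: MeOAc, LiN(iPr)2, THF, −78 °C (5 equiv of enolate); then 19, −78 → −40 °C; aq. NH4Cl, then 1 M HCl to pH 3
Reagents that add atoms: methyl acetate, CC(=O)OC
Why: Claisen-type acylation of the lithium enolate of methyl acetate by the δ-lactone (addition, ring opening to the β-keto ester enolate), run while C5 is a carboxylate and C8 carries no carbonyl group, so neither centre has an acidic α-hydrogen.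

**Step 13**
Reactants: 20 hydroxy keto ester acid
Product: 22 (4aR,5S,8R,8aS)-3,6-dihexadecyl-2-(methoxycarbonyl)-1-oxo-1,4,4a,5,8,8a-hexahydronaphthalene-5,8-dicarboxylic acid, via diketo diacid 21 (not isolated)
Conditions: CrO3, H2SO4, H2O, acetone, 0 °C; extraction; then piperidine, AcOH, 4 Å MS, PhMe, 40 °C
Reagents that add atoms: water, O
Why: Jones oxidation turns the secondary alcohol into the C3 ketone and the primary silyl ether, cleaved in the acidic medium, into the C8 carboxylic acid; the 1,5-diketone then closes ring B by amine-mediated intramolecular Knoevenagel condensation of the β-keto ester methylene C2 onto the C3 ketone (six-membered ring, dehydration into conjugation), the carboxylates protecting C5 and C8 from epimerisation.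

**Step 14**
Reactants: 22 enone diacid
Product: 23 trimethyl (4aR,5S,8R,8aS)-3,6-dihexadecyl-1-oxo-1,4,4a,5,8,8a-hexahydronaphthalene-2,5,8-tricarboxylate
Conditions: TMSCHN2, PhMe/MeOH 4:1, 0 °C
Reagents that add atoms: (trimethylsilyl)diazomethane, C[Si](C)(C)C=[N+]=[N-]
Why: Methyl esterification of both carboxylic acids under neutral conditions, which should leave the epimerisable centres C5, C8 and C8a untouched.

**Compound list**

1 | heptadecan-1-ol | CCCCCCCCCCCCCCCCCO | starting material
2 | allyl acetate | C=CCOC(C)=O | starting material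
3 | (4R)-icos-1-en-4-ol | C=CC[C@H](O)CCCCCCCCCCCCCCCC | intermediate
4 | acryloyl chloride | C=CC(=O)Cl | starting material
5 | (4R)-icos-1-en-4-yl prop-2-enoate | C=CC[C@H](OC(=O)C=C)CCCCCCCCCCCCCCCC | intermediate
6 | (6R)-6-hexadecyl-5,6-dihydro-2H-pyran-2-one | CCCCCCCCCCCCCCCC[C@@H]1CC=CC(=O)O1 | intermediate
7 | pentadecylmagnesium bromide | CCCCCCCCCCCCCCC[Mg]Br | starting material
8 | 3-chloro-2-(chloromethyl)prop-1-ene | C=C(CCl)CCl | starting material
9 | 2-(chloromethyl)octadec-1-ene | C=C(CCl)CCCCCCCCCCCCCCCC | intermediate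
10 | [(tert-butyldimethylsilyl)oxy]acetaldehyde | O=CCO[Si](C)(C)C(C)(C)C | starting material
11 | N-methoxy-N-methyl-2-(triphenyl-λ5-phosphanylidene)acetamide | CON(C)C(=O)C=P(c1ccccc1)(c1ccccc1)c1ccccc1 | starting material
12 | (2E)-4-[(tert-butyldimethylsilyl)oxy]-N-methoxy-N-methylbut-2-enamide | CON(C)C(=O)/C=C/CO[Si](C)(C)C(C)(C)C | intermediate
13 | (2-methylideneoctadecyl)magnesium chloride | C=C(C[Mg]Cl)CCCCCCCCCCCCCCCC | intermediate (not isolated)
14 | (2E)-1-[(tert-butyldimethylsilyl)oxy]-6-methylidenedocos-2-en-4-one | CC(C)(C)[Si](C)(C)OC/C=C/C(=O)CC(=C)CCCCCCCCCCCCCCCC | intermediate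
15 | (2E,4Z)-1,4-bis[(tert-butyldimethylsilyl)oxy]-6-methylidenedocosa-2,4-diene | CC(C)(C)[Si](C)(C)OC/C=C/C(O[Si](C)(C)C(C)(C)C)=C/C(=C)CCCCCCCCCCCCCCCC | intermediate
16 | (3R)-6-[(tert-butyldimethylsilyl)oxy]-8-{[(tert-butyldimethylsilyl)oxy]methyl}-3-hexadecyl-5-(octadec-1-en-2-yl)-3,4,4a,5,8,8a-hexahydro-1H-isochromen-1-one, all-cis at C4a, C5, C8, C8a | CC(C)(C)[Si](C)(C)OC1=C[C@@H](CO[Si](C)(C)C(C)(C)C)[C@H]2C(=O)O[C@H](CCCCCCCCCCCCCCCC)C[C@H]2[C@H]1C(=C)CCCCCCCCCCCCCCCC | intermediate
17 | 2-[(6R)-3-{1-[(tert-butyldimethylsilyl)oxy]-3-oxopropan-2-yl}-6-hexadecyl-2-oxooxan-4-yl]-3-methylidenenonadecanoic acid | O=C[C@@H](CO[Si](C)(C)C(C)(C)C)[C@H]1C(=O)O[C@H](CCCCCCCCCCCCCCCC)C[C@H]1[C@@H](C(=C)CCCCCCCCCCCCCCCC)C(=O)O | intermediate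
18 | 2-[(6R)-3-{1-[(tert-butyldimethylsilyl)oxy]but-3-en-2-yl}-6-hexadecyl-2-oxooxan-4-yl]-3-methylidenenonadecanoic acid | C=C[C@@H](CO[Si](C)(C)C(C)(C)C)[C@H]1C(=O)O[C@H](CCCCCCCCCCCCCCCC)C[C@H]1[C@@H](C(=C)CCCCCCCCCCCCCCCC)C(=O)O | intermediate
19 | (3R)-8-{[(tert-butyldimethylsilyl)oxy]methyl}-3,6-dihexadecyl-1-oxo-3,4,4a,5,8,8a-hexahydro-1H-isochromene-5-carboxylic acid, cis-fused, H-8 cis and H-5 trans to H-4a | CCCCCCCCCCCCCCCCC1=C[C@@H](CO[Si](C)(C)C(C)(C)C)[C@H]2C(=O)O[C@H](CCCCCCCCCCCCCCCC)C[C@H]2[C@@H]1C(=O)O | intermediate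
20 | 2-hexadecyl-6-[(2R)-2-hydroxyoctadecyl]-5-(3-methoxy-3-oxopropanoyl)-4-{[(tert-butyldimethylsilyl)oxy]methyl}cyclohex-2-ene-1-carboxylic acid, 4,5-cis, 5,6-cis, 1,6-trans | CCCCCCCCCCCCCCCCC1=C[C@@H](CO[Si](C)(C)C(C)(C)C)[C@@H](C(=O)CC(=O)OC)[C@@H](C[C@H](O)CCCCCCCCCCCCCCCC)[C@@H]1C(=O)O | intermediate
21 | 2-hexadecyl-5-(3-methoxy-3-oxopropanoyl)-6-(2-oxooctadecyl)cyclohex-2-ene-1,4-dicarboxylic acid, 4,5-cis, 5,6-cis, 1,6-trans | CCCCCCCCCCCCCCCCC1=C[C@@H](C(=O)O)[C@@H](C(=O)CC(=O)OC)[C@@H](CC(=O)CCCCCCCCCCCCCCCC)[C@@H]1C(=O)O | intermediate (not isolated)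
22 | (4aR,5S,8R,8aS)-3,6-dihexadecyl-2-(methoxycarbonyl)-1-oxo-1,4,4a,5,8,8a-hexahydronaphthalene-5,8-dicarboxylic acid | CCCCCCCCCCCCCCCCC1=C[C@@H](C(=O)O)[C@H]2C(=O)C(C(=O)OC)=C(CCCCCCCCCCCCCCCC)C[C@H]2[C@@H]1C(=O)O | intermediate
23 | trimethyl (4aR,5S,8R,8aS)-3,6-dihexadecyl-1-oxo-1,4,4a,5,8,8a-hexahydronaphthalene-2,5,8-tricarboxylate | CCCCCCCCCCCCCCCCC1=C[C@@H](C(=O)OC)[C@H]2C(=O)C(C(=O)OC)=C(CCCCCCCCCCCCCCCC)C[C@H]2[C@@H]1C(=O)OC | target

**Step count and risks**

Total steps: 14. Longest linear sequence: 10 steps (steps 4, 6, 7 and 8–14, or equally steps 1–3 and 8–14).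

Steps most likely to fail:

Step 8. The unactivated unsaturated lactone may react too slowly, so that the diene decomposes or isomerises at the temperature needed, and regio- or facial selectivity may erode. The fallback sets out from 6 and activates the dienophile with a removable α-halogen. Bromine addition in CH2Cl2 gives (6R)-3,4-dibromo-6-hexadecyloxan-2-one F1, which is not isolated, and Et3N eliminates HBr to give (6R)-3-bromo-6-hexadecyl-5,6-dihydro-2H-pyran-2-one F2. This α-bromo lactone should undergo cycloaddition with 15 at lower temperature with the same endo and anti-facial sense to give the 8a-bromo adduct F3. Radical debromination (Bu3SnH, AIBN, PhH, 80 °C), with hydrogen delivered to the convex face so that the cis fusion is kept, returns to 16.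

Step 13. Three events run in one operation; the alkene may migrate through the β,γ-unsaturated aldehyde formed on the way to the C8 acid, and C8a may epimerise during ring closure. The fallback sets out from 20 and separates the events. Dess–Martin oxidation of the carbinol gives the diketone silyl ether acid F4. Piperidinium acetate closes ring B to the enone silyl ether acid F5 with the silyl ether intact. HF·pyridine frees the primary alcohol F6. Oxidation with TEMPO (cat.) and PhI(OAc)2, followed by buffered NaClO2, gives 22.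

Step 9. Ozone may also attack the 1,1-disubstituted alkene or over-oxidise the aldehyde. The fallback sets out from 16 and uses a two-stage cleavage. Dihydroxylation of the enol ether alone (OsO4 2 mol %, N-methylmorpholine N-oxide, acetone/H2O, 0 °C) gives the α-hydroxy ketone F7 with loss of the silyl group. NaIO4 in THF/H2O cleaves it to the aldehyde and the carboxylic acid, which is 17.

**Further compounds**

F1 | step 8 | (6R)-3,4-dibromo-6-hexadecyloxan-2-one (mixture at C3 and C4, not isolated) | CCCCCCCCCCCCCCCC[C@@H]1CC(Br)C(Br)C(=O)O1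
F2 | step 8 | (6R)-3-bromo-6-hexadecyl-5,6-dihydro-2H-pyran-2-one | CCCCCCCCCCCCCCCC[C@@H]1CC=C(Br)C(=O)O1
F3 | step 8 | 8a-bromo analogue of 16, (3R)-8a-bromo-6-[(tert-butyldimethylsilyl)oxy]-8-{[(tert-butyldimethylsilyl)oxy]methyl}-3-hexadecyl-5-(octadec-1-en-2-yl)-3,4,4a,5,8,8a-hexahydro-1H-isochromen-1-one | CC(C)(C)[Si](C)(C)OC1=C[C@@H](CO[Si](C)(C)C(C)(C)C)[C@@]2(Br)C(=O)O[C@H](CCCCCCCCCCCCCCCC)C[C@H]2[C@H]1C(=C)CCCCCCCCCCCCCCCC
F4 | step 13 | 2-hexadecyl-5-(3-methoxy-3-oxopropanoyl)-6-(2-oxooctadecyl)-4-{[(tert-butyldimethylsilyl)oxy]methyl}cyclohex-2-ene-1-carboxylic acid | CCCCCCCCCCCCCCCCC1=C[C@@H](CO[Si](C)(C)C(C)(C)C)[C@@H](C(=O)CC(=O)OC)[C@@H](CC(=O)CCCCCCCCCCCCCCCC)[C@@H]1C(=O)O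
F5 | step 13 | 8-{[(tert-butyldimethylsilyl)oxy]methyl}-3,6-dihexadecyl-2-(methoxycarbonyl)-1-oxo-1,4,4a,5,8,8a-hexahydronaphthalene-5-carboxylic acid (configuration as in 22) | CCCCCCCCCCCCCCCCC1=C[C@@H](CO[Si](C)(C)C(C)(C)C)[C@H]2C(=O)C(C(=O)OC)=C(CCCCCCCCCCCCCCCC)C[C@H]2[C@@H]1C(=O)O
F6 | step 13 | 3,6-dihexadecyl-8-(hydroxymethyl)-2-(methoxycarbonyl)-1-oxo-1,4,4a,5,8,8a-hexahydronaphthalene-5-carboxylic acid (configuration as in 22) | CCCCCCCCCCCCCCCCC1=C[C@@H](CO)[C@H]2C(=O)C(C(=O)OC)=C(CCCCCCCCCCCCCCCC)C[C@H]2[C@@H]1C(=O)O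
F7 | step 9 | (3R)-8-{[(tert-butyldimethylsilyl)oxy]methyl}-3-hexadecyl-7-hydroxy-5-(octadec-1-en-2-yl)hexahydro-1H-isochromene-1,6-dione (either C7 epimer; other centres as in 16) | O=C1C(O)[C@@H](CO[Si](C)(C)C(C)(C)C)[C@H]2C(=O)O[C@H](CCCCCCCCCCCCCCCC)C[C@H]2[C@H]1C(=C)CCCCCCCCCCCCCCCC
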